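In a one-step world, all starting material lost would appear as target. Saturday's run says otherwise: after 4.00 d at 42 °C it has lost 29.3% of its charge but shows 10.8% target. I book the rest as quenched substrate, and any isomer of the product hides in that figure. Dividing by the mean protic impurity over that interval gives a quench price of 0.140 mM⁻¹: quenched substrate made per target made, per millimolar of protic impurity present. This is a selectivity factor. Friday's first reading, from another charge, gives 0.132 mM⁻¹.

| flask | starting material | protic impurity | temperature | remark | time |
|---|---|---|---|---|---|
| Friday's | 0.027 M | 9.5 mM | 42 °C | run made earlier |  |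
| Sunday's | 0.042 M | 9.5 mM | 92 °C | run made earlier |  |
| Saturday's | 0.019 M | 14 mM | 42 °C | run made earlier |  |
| theta | 0.019 M | 9.50 mM | 80 °C |  | 15 d |
| eta | 0.019 M | 9.50 mM | 20 °C |  | 15 d |
| alpha | 0.019 M | 9.50 mM | 50 °C |  | 15 d |
| delta | 0.019 M | 9.50 mM | 110 °C |  | 15 d |

- Friday's (time / d: target / %, starting material / %): 5.00: 14.1, 71.8; 15.0: 29.7, 43.3; 25.0: 38.7, 29.8; 40.0: 44.7, 19.4; 60.0: 47.4, 12.1
- Sunday's (time / d: target / %, starting material / %): 0.833: 7.7, 42.1; 2.00: 6.0, 31.0; 3.00: 5.3, 28.7; 4.00: 5.3, 28.1; 6.00: 4.7, 27.7
- Saturday's (time / d: target / %, starting material / %): 4.00: 10.8, 70.7; 8.00: 18.4, 52.4; 15.0: 26.4, 33.0; 30.0: 33.7, 15.2; 60.0: 34.4, 5.9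

(standard deviation of a reading: 0.3 percentage points)

- reactions considered so far: starting material <-> target; starting material <-> isomer of the product; target <-> isomer of the product; starting material + protic impurity -> quenched substrate

- which flask leads in amount of target, in percent of the starting material charged ("all alike" within 1.5 percentage points) (theta / eta / alpha / delta / all alike)
- how much target is there at the end, in percent of the starting material charged: theta
- how much target is there at the end, in percent of the starting material charged: eta
- how much target is there at the end, in percent of the starting material charged: alpha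
- how much target is there at the end, in percent of the starting material charged: delta

I must choose the bath for a charge with 9.50 mM protic impurity. At Saturday's temperature, the price gives 1.33 quenched substrate per target at the start, so target takes 42.9% of the loss then. Heat looks poor: Sunday's run at 92 °C shows 4.7% target at 6.00 d. Friday's run at 42 °C shows 29.7% at 15.0 d. I therefore run alpha, at 50 °C, and expect it to lead.

The forecast also picks alpha, on the ground that “Isomer dominates when hot”.

| Target at the end | theta | eta | alpha | delta |
|---|---|---|---|---|
| Forecast | 6.5% | 7.5% | 37% | 1.3% |
| Flask | 5.61% | 2.09% | 42.0% | 1.60% |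

    starting material ⇌ target (K = 0.390, k = 3.20 × 10⁻⁵ s⁻¹, Ea = 108 kJ mol⁻¹, ΔH = −65.0 kJ mol⁻¹)
    starting material ⇌ isomer of the product (K = 2.10, k = 1.48 × 10⁻⁶ s⁻¹, Ea = 116 kJ mol⁻¹, ΔH = −25.0 kJ mol⁻¹)
    target ⇌ isomer of the product (k = 4.95 × 10⁻⁶ s⁻¹, Ea = 121 kJ mol⁻¹)
    starting material + protic impurity → quenched substrate (k = 6.66 × 10⁻⁴ M⁻¹ s⁻¹, Ea = 62.0 kJ mol⁻¹)
    (constants at 80 °C)

Alpha leads, and the two part at eta, which holds 9.26% quenched substrate beside 2.09% target. In alpha at 15.0 d, starting material has a half-life of 7.6 d by the forward step to target alone and 25 d by the quench, so the quench takes starting material at 0.308 of that forward rate, with 36% of the protic impurity left. That ratio counts the forward step only; taking each step net, alpha makes target at 1.63 times the rate at which it uses target up. The price, read at 42 °C, gives 0.484 there, so alpha scales it by 0.637. For a neighbour flask like alpha but with 0.0024 M protic impurity, price and scale give 0.214 quenched substrate per target, forward steps only, at the start. Its computed end holds 53.0% target and 9.02% quenched substrate, a ratio of 0.170.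

The numbers in the tables were computed for an exercise; scatter was added.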